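**Plan**

- Retrosynthesis: remove the two angelates and the 8α,9α-epoxide; read the 2β-OH/10α-O pair across the quaternary C1 as a β-hydroxy ketone, i.e. a Δ2-isoxazoline, and cut C10–C1 together with O–C2 (nitrile oxide plus ring alkene C1=C2); then cut C8=C9 (lactone ring-closing metathesis), C6–C7 (allylation), C1=C2 (ring-closing metathesis) and C5–C1 (epoxide opening).
- Forward: acyclic Sharpless epoxy alcohol → cyclopentene (five-membered ring) → C6–C10 chain with its Z alkene locked in a δ-lactone → seven-membered ring by intramolecular nitrile oxide cycloaddition → N–O cleavage, two hydroxyl-directed steps, esters.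
- Stereochemistry: C4 and C5 from the asymmetric epoxidation and its anti opening; C6 by chelation to the 4-OH; C1 and C2 in the key step (tether from C5, suprafacial addition); C10 by hydride delivery from O-2; C8/C9 by oxygen delivery from the 10-OH; ester geometry from (Z)-angelic acid.
- Enabling feature: O-2 and C10 are cis on the cyclopentane, the C1/C5 ring fusion is cis, and C2–O/C10–O are 1,3-related across the quaternary C1, so a C10 dipole tethered through C5 can add across C1=C2 of a cyclopentene and close the seven-membered ring (C1, C5–C10) in one event.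

Key step: step 14

Remark: atom labels follow the hydroazulene ("daucane") numbering C1 (quaternary ring-fusion carbon, bears C15H3), C2, C3, C4 (bears isopropyl), C5 (ring-fusion CH), C6, C7, C8 (bears C14H3), C9, C10 (bonded to C1); α is the face of H-5 and the C1 methyl, β the opposite face; all bicyclic compounds are cis-fused (15-CH3 and H-5 α); the same labels are used for the corresponding atoms of earlier intermediates.

**Route**

Step 1
Reactants: 1 3-methylbut-1-yne
Product: 3 4-methylpent-2-yn-1-ol, via lithium acetylide 2 (not isolated)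
Conditions: n-BuLi, THF, −78 °C; (CH2O)n, −78 °C → rt; then H2O
Reagents that add atoms: formaldehyde (as paraformaldehyde) C=O
Why: Acetylide addition to formaldehyde (alkynylation) should give the propargylic alcohol that carries future C6 (CH2OH), C5, C4 and the isopropyl group; no stereocentre is formed.

Step 2
Reactants: 3 4-methylpent-2-yn-1-ol
Product: 5 (2Z)-3-iodo-4-methylpent-2-en-1-ol, via cyclic sodium alkenylalanate 4 (not isolated)
Conditions: NaAlH2(OCH2CH2OCH3)2, THF, 0 °C → rt; EtOAc; then I2, −78 °C → 0 °C; then H2O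
Reagents that add atoms: iodine II
Why: Hydroxyl-directed trans-hydroalumination of the propargylic alcohol should place aluminium on C4 in a five-membered alkenylalanate, and iodinolysis with retention then gives the Z vinyl iodide (iodine cis to CH2OH).

Step 3
Reactants: 5 (2Z)-3-iodo-4-methylpent-2-en-1-ol
Product: 6 (2E)-3-(propan-2-yl)hexa-2,5-dien-1-ol
Conditions: allyltributylstannane, Pd2(dba)3 (cat.), AsPh3, DMF, 50 °C
Reagents that add atoms: allyltributylstannane C=CC[Sn](CCCC)(CCCC)CCCC
Why: Stille coupling proceeds with retention at the alkenyl carbon, so the allyl group (future C3 and C2) should end cis to CH2OH, the alkene geometry that the epoxide stereochemistry requires.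

Step 4
Reactants: 6 (2E)-3-(propan-2-yl)hexa-2,5-dien-1-ol
Product: 7 [(2S,3S)-3-(propan-2-yl)-3-(prop-2-en-1-yl)oxiran-2-yl]methanol
Conditions: Ti(OiPr)4 (cat.), L-(+)-diethyl tartrate (cat.), t-BuOOH, 4 Å molecular sieves, CH2Cl2, −20 °C
Reagents that add atoms: tert-butyl hydroperoxide CC(C)(C)OO
Why: Sharpless asymmetric epoxidation with the L-(+)-tartrate should deliver oxygen to the face that gives the (2S,3S)-epoxide (same facial sense as for other E 3,3-disubstituted allylic alcohols), which fixes the tertiary C4–O stereocentre and the absolute series while the unactivated terminal alkene stays untouched.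

Step 5
Reactants: 7 [(2S,3S)-3-(propan-2-yl)-3-(prop-2-en-1-yl)oxiran-2-yl]methanol
Product: 8 (2R,3S)-2-(prop-1-en-2-yl)-3-(propan-2-yl)hex-5-ene-1,3-diol
Conditions: CH2=C(CH3)MgBr (3.5 equiv), CuI (cat.), THF, −30 °C → 0 °C; then H2O
Reagents that add atoms: isopropenylmagnesium bromide CC(=C)[Mg]Br
Why: Copper-catalysed Grignard opening of the 2,3-epoxy alcohol should occur at the secondary epoxide carbon (C5) because the other one (C4) is fully substituted, with SN2 inversion, so C5 is set anti to the tertiary 4-OH and the C5–C1 bond is made.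

Step 6
Reactants: 8 (2R,3S)-2-(prop-1-en-2-yl)-3-(propan-2-yl)hex-5-ene-1,3-diol
Product: 9 (1S,2R)-2-(hydroxymethyl)-3-methyl-1-(propan-2-yl)cyclopent-3-en-1-ol
Conditions: second-generation Grubbs catalyst (3 mol %), CH2Cl2, 40 °C
Reagents that add atoms: none
Why: Ring-closing metathesis of the allyl and isopropenyl groups should close the cyclopentene with the trisubstituted C1=C2 double bond; no stereocentre is touched, and CH2OH (C6) ends cis to the 4-OH.

Step 7
Reactants: 9 (1S,2R)-2-(hydroxymethyl)-3-methyl-1-(propan-2-yl)cyclopent-3-en-1-ol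
Product: 10 (1S,5S)-5-hydroxy-2-methyl-5-(propan-2-yl)cyclopent-2-ene-1-carbaldehyde
Conditions: TEMPO (cat.), PhI(OAc)2, CH2Cl2, 0 °C → rt; used crude
Reagents that add atoms: none
Why: Nitroxyl-catalysed oxidation is selective for the primary alcohol over the tertiary one and is non-basic, which should preserve the α-stereocentre (C5) of the β,γ-unsaturated aldehyde.

Step 8
Reactants: 10 (1S,5S)-5-hydroxy-2-methyl-5-(propan-2-yl)cyclopent-2-ene-1-carbaldehyde
Product: 11 (1S,2R)-2-[(1R)-1-hydroxy-3-methylbut-3-en-1-yl]-3-methyl-1-(propan-2-yl)cyclopent-3-en-1-ol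
Conditions: indium powder, 3-bromo-2-methylprop-1-ene, THF/H2O (1:1), rt
Reagents that add atoms: 3-bromo-2-methylprop-1-ene CC(=C)CBr
Why: In this Barbier-type allylation in water the free 4-OH and the aldehyde oxygen should chelate indium in a six-membered ring cis-fused to the cyclopentene, so the allyl group attacks the convex face (anti to C1) and gives the 1,3-anti diol, i.e. the (R) carbinol C6.

Step 9
Reactants: 11 (1S,2R)-2-[(1R)-1-hydroxy-3-methylbut-3-en-1-yl]-3-methyl-1-(propan-2-yl)cyclopent-3-en-1-ol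
Product: 12 (1R)-1-[(1R,5S)-5-hydroxy-2-methyl-5-(propan-2-yl)cyclopent-2-en-1-yl]-3-methylbut-3-en-1-yl prop-2-enoate
Conditions: acryloyl chloride, iPr2NEt, CH2Cl2, −78 °C → 0 °C
Reagents that add atoms: acryloyl chloride C=CC(=O)Cl
Why: O-Acylation should take place only at the secondary 6-OH (the tertiary 4-OH is too hindered) and brings in C9 and C10.

Step 10
Reactants: 12 (1R)-1-[(1R,5S)-5-hydroxy-2-methyl-5-(propan-2-yl)cyclopent-2-en-1-yl]-3-methylbut-3-en-1-yl prop-2-enoate
Product: 13 (6R)-6-[(1R,5S)-5-hydroxy-2-methyl-5-(propan-2-yl)cyclopent-2-en-1-yl]-4-methyl-5,6-dihydro-2H-pyran-2-one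
Conditions: second-generation Grubbs catalyst (5 mol %), toluene, 80 °C, 3 mM
Reagents that add atoms: none
Why: Ring-closing metathesis of the acrylate with the 1,1-disubstituted alkene should give the 4-methyl-5,6-dihydropyran-2-one, whose six-membered ring forces the Z geometry of C8=C9 that the seven-membered ring needs later.

Step 11
Reactants: 13 (6R)-6-[(1R,5S)-5-hydroxy-2-methyl-5-(propan-2-yl)cyclopent-2-en-1-yl]-4-methyl-5,6-dihydro-2H-pyran-2-one
Product: 14 (6R)-6-[(1R,5S)-5-hydroxy-2-methyl-5-(propan-2-yl)cyclopent-2-en-1-yl]-4-methyl-5,6-dihydro-2H-pyran-2-ol (both anomers)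
Conditions: iBu2AlH (2.3 equiv), CH2Cl2, −78 °C; aq. potassium sodium tartrate
Reagents that add atoms: none
Why: Partial hydride reduction of the lactone at low temperature should stop at the lactol (stable tetrahedral aluminate), a masked Z hydroxy-enal that cannot isomerise to the E enal.

Step 12
Reactants: 14 (6R)-6-[(1R,5S)-5-hydroxy-2-methyl-5-(propan-2-yl)cyclopent-2-en-1-yl]-4-methyl-5,6-dihydro-2H-pyran-2-ol
Product: 15 (1S,2R)-2-[(1R,3Z,5E)-1-hydroxy-5-(hydroxyimino)-3-methylpent-3-en-1-yl]-3-methyl-1-(propan-2-yl)cyclopent-3-en-1-ol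
Conditions: NH2OH·HCl, pyridine, EtOH, 0 °C → rt
Reagents that add atoms: hydroxylamine hydrochloride NO.Cl
Why: Oxime condensation should trap the open-chain aldehyde form of the lactol with retention of the Z C8=C9 alkene.

Step 13
Reactants: 15 (1S,2R)-2-[(1R,3Z,5E)-1-hydroxy-5-(hydroxyimino)-3-methylpent-3-en-1-yl]-3-methyl-1-(propan-2-yl)cyclopent-3-en-1-ol
Product: 17 (1S,2R)-2-[(1R,3Z,5E)-1-{[tert-butyl(dimethyl)silyl]oxy}-5-(hydroxyimino)-3-methylpent-3-en-1-yl]-3-methyl-1-(propan-2-yl)cyclopent-3-en-1-ol, via bis-silyl ether 16 (not isolated)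
Conditions: TBSCl (2.6 equiv), imidazole, DMF, rt; then K2CO3 (cat.), MeOH, 0 °C
Reagents that add atoms: tert-butyldimethylsilyl chloride CC(C)(C)[Si](C)(C)Cl
Why: Silyl ether formation should occur at the secondary 6-OH and the oxime oxygen (the tertiary 4-OH is inert), and mild methanolysis then cleaves only the labile N–O–Si bond, leaving O-6 protected so that it cannot add to the nitrile oxide.

Step 14
Reactants: 17 (1S,2R)-2-[(1R,3Z,5E)-1-{[tert-butyl(dimethyl)silyl]oxy}-5-(hydroxyimino)-3-methylpent-3-en-1-yl]-3-methyl-1-(propan-2-yl)cyclopent-3-en-1-ol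
Product: 20 6α-[tert-butyl(dimethyl)silyloxy]-2β,10-(epoxynitrilo)dauc-8-en-4β-ol (tricyclic Δ2-isoxazoline), via hydroximoyl chloride 18 (not isolated), via nitrile oxide 19 (not isolated)
Conditions: aq. NaOCl (slow addition), Et3N (cat.), CH2Cl2, 0 °C → rt, 2 mM
Reagents that add atoms: none
Why: Hypochlorite should chlorinate the aldoxime and loss of HCl then gives the conjugated nitrile oxide 19, which adds suprafacially across the trisubstituted ring alkene C1=C2 in a concerted [3+2] cycloaddition (intramolecular nitrile oxide–alkene cycloaddition, the isoxazoline equivalent of an aldol), forming C10–C1 and O–C2 together. The seven-membered carbocycle closes in the fused (exo) mode, C10 bonding to the proximal alkene carbon C1 so that C2 stays outside the new carbocycle, and the isoxazoline (C10=N–O–C2–C1) closes as the five-membered cycloadduct ring. The quaternary centre C1 is controlled by the C5 stereocentre, because the tether C6–C10 can reach only the ring face that carries C6, which gives the cis ring fusion with the methyl group on the α face. C2 is controlled by the suprafacial course of the cycloaddition, so its oxygen is cis to C10 on the cyclopentane (2β). The step needs regioselectivity for C1 over C2 and chemoselectivity against furoxan dimerisation; the short tether, held in a U shape by the Z C8=C9 double bond, should favour the fused seven-membered mode over the bridged eight-membered one, and high dilution should suppress dimerisation.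

Step 15
Reactants: 20 6α-[tert-butyl(dimethyl)silyloxy]-2β,10-(epoxynitrilo)dauc-8-en-4β-ol
Product: 22 6α-[tert-butyl(dimethyl)silyloxy]-2β,4β-dihydroxydauc-8-en-10-one, via hydroxy imine 21 (not isolated)
Conditions: Mo(CO)6 (1.2 equiv), CH3CN/H2O (15:1), 80 °C
Reagents that add atoms: water O
Why: Reductive N–O cleavage of the isoxazoline by Mo(CO)6 and hydrolysis of the resulting conjugated imine should unmask the β-hydroxy enone without reducing the alkene; C1 being quaternary, dehydration cannot occur and no stereocentre changes.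

Step 16
Reactants: 22 6α-[tert-butyl(dimethyl)silyloxy]-2β,4β-dihydroxydauc-8-en-10-one
Product: 23 6α-[tert-butyl(dimethyl)silyloxy]-4β,10α-dihydroxydauc-8-en-2β-yl pent-4-enoate
Conditions: SmI2 (0.3 equiv), pent-4-enal (8 equiv), THF, −10 °C
Reagents that add atoms: pent-4-enal C=CCCC=O
Why: In this Evans–Tishchenko reduction the samarium-bound hemiacetal of O-2 with pent-4-enal should transfer hydride through a six-membered chair to the β face of the C10 ketone, setting the 10α-alcohol (1,3-anti to O-2) and leaving O-2 as its pent-4-enoate, which tells the two secondary hydroxyls apart.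

Step 17
Reactants: 23 6α-[tert-butyl(dimethyl)silyloxy]-4β,10α-dihydroxydauc-8-en-2β-yl pent-4-enoate
Product: 24 6α-[tert-butyl(dimethyl)silyloxy]-8α,9α-epoxy-4β,10α-dihydroxydaucan-2β-yl pent-4-enoate
Conditions: VO(acac)2 (5 mol %), t-BuOOH (1.5 equiv), CH2Cl2, 0 °C → rt
Reagents that add atoms: tert-butyl hydroperoxide CC(C)(C)OO
Why: Hydroxyl-directed vanadium-catalysed epoxidation should deliver oxygen from the vanadate ester of the 10α-allylic alcohol to the α face of C8=C9, setting C8 and C9 syn to O-10, while the undirected terminal alkene of the pentenoate stays.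

Step 18
Reactants: 24 6α-[tert-butyl(dimethyl)silyloxy]-8α,9α-epoxy-4β,10α-dihydroxydaucan-2β-yl pent-4-enoate
Product: 25 8α,9α-epoxy-4β,6α,10α-trihydroxydaucan-2β-yl pent-4-enoate
Conditions: HF·pyridine, pyridine, THF, 0 °C → rt
Reagents that add atoms: none
Why: Fluoride-mediated desilylation under buffered conditions should free the 6α-OH without opening the epoxide or moving the ester.

Step 19
Reactants: 25 8α,9α-epoxy-4β,6α,10α-trihydroxydaucan-2β-yl pent-4-enoate; 26 angelic acid [(2Z)-2-methylbut-2-enoic acid] (2 equivalents react)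
Product: 27 6α,10α-bis[(2Z)-2-methylbut-2-enoyloxy]-8α,9α-epoxy-4β-hydroxydaucan-2β-yl pent-4-enoate
Conditions: 26 (5 equiv), 2,4,6-trichlorobenzoyl chloride (5 equiv), Et3N, toluene, rt; then 25, toluene, 80 °C
Reagents that add atoms: none
Why: Yamaguchi esterification through the mixed 2,4,6-trichlorobenzoic anhydride, run without a nucleophilic catalyst, should acylate both secondary hydroxyls without isomerising angelate to tiglate, and the tertiary 4-OH does not react.

Step 20
Reactants: 27 6α,10α-bis[(2Z)-2-methylbut-2-enoyloxy]-8α,9α-epoxy-4β-hydroxydaucan-2β-yl pent-4-enoate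
Product: 28 6α,10α-bis[(2Z)-2-methylbut-2-enoyloxy]-8α,9α-epoxydaucane-2β,4β-diol, (1R,2S,4S,5R,6R,8S,9R,10R), CNP0265715.2
Conditions: N-iodosuccinimide (3 equiv), THF/H2O (4:1), 0 °C → rt, dark
Reagents that add atoms: none
Why: Iodolactonisation-type cleavage of the pent-4-enoate (iodonium activation of the terminal alkene, attack by the ester carbonyl oxygen, hydrolysis) should release the 2β-OH under neutral conditions, so the electron-poor angelates neither react nor migrate and the epoxide is not exposed to an alkoxide.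

**Compound list**

1 | 3-methylbut-1-yne | C#CC(C)C | starting material
2 | lithium 3-methylbut-1-yn-1-ide | [Li]C#CC(C)C | intermediate
3 | 4-methylpent-2-yn-1-ol | OCC#CC(C)C | intermediate
4 | sodium 2,2-bis(2-methoxyethoxy)-3-(propan-2-yl)-2,5-dihydro-1,2-oxaaluminol-2-uide (cyclic alkenylalanate) | CC(C)C1=CCO[Al-]1(OCCOC)OCCOC.[Na+] | intermediate
5 | (2Z)-3-iodo-4-methylpent-2-en-1-ol | OC/C=C(\I)C(C)C | intermediate
6 | (2E)-3-(propan-2-yl)hexa-2,5-dien-1-ol | OC/C=C(\CC=C)C(C)C | intermediate
7 | [(2S,3S)-3-(propan-2-yl)-3-(prop-2-en-1-yl)oxiran-2-yl]methanol | OC[C@@H]1O[C@@]1(CC=C)C(C)C | intermediate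
8 | (2R,3S)-2-(prop-1-en-2-yl)-3-(propan-2-yl)hex-5-ene-1,3-diol | OC[C@@H](C(C)=C)[C@](O)(CC=C)C(C)C | intermediate
9 | (1S,2R)-2-(hydroxymethyl)-3-methyl-1-(propan-2-yl)cyclopent-3-en-1-ol | OC[C@H]1C(C)=CC[C@]1(O)C(C)C | intermediate
10 | (1S,5S)-5-hydroxy-2-methyl-5-(propan-2-yl)cyclopent-2-ene-1-carbaldehyde | O=C[C@H]1C(C)=CC[C@]1(O)C(C)C | intermediate
11 | (1S,2R)-2-[(1R)-1-hydroxy-3-methylbut-3-en-1-yl]-3-methyl-1-(propan-2-yl)cyclopent-3-en-1-ol | O[C@H](CC(C)=C)[C@H]1C(C)=CC[C@]1(O)C(C)C | intermediate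
12 | (1R)-1-[(1R,5S)-5-hydroxy-2-methyl-5-(propan-2-yl)cyclopent-2-en-1-yl]-3-methylbut-3-en-1-yl prop-2-enoate | C=CC(=O)O[C@H](CC(C)=C)[C@H]1C(C)=CC[C@]1(O)C(C)C | intermediate
13 | (6R)-6-[(1R,5S)-5-hydroxy-2-methyl-5-(propan-2-yl)cyclopent-2-en-1-yl]-4-methyl-5,6-dihydro-2H-pyran-2-one | O=C1C=C(C)C[C@@H](O1)[C@H]2C(C)=CC[C@]2(O)C(C)C | intermediate
14 | (6R)-6-[(1R,5S)-5-hydroxy-2-methyl-5-(propan-2-yl)cyclopent-2-en-1-yl]-4-methyl-5,6-dihydro-2H-pyran-2-ol (both anomers, C2 of the pyran undefined) | OC1C=C(C)C[C@@H](O1)[C@H]2C(C)=CC[C@]2(O)C(C)C | intermediate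
15 | (1S,2R)-2-[(1R,3Z,5E)-1-hydroxy-5-(hydroxyimino)-3-methylpent-3-en-1-yl]-3-methyl-1-(propan-2-yl)cyclopent-3-en-1-ol | O[C@H](C/C(C)=C\C=N\O)[C@H]1C(C)=CC[C@]1(O)C(C)C | intermediate
16 | bis-silyl ether of 15 (TBS on O-6 and on the oxime oxygen) | CC(C)(C)[Si](C)(C)O[C@H](C/C(C)=C\C=N\O[Si](C)(C)C(C)(C)C)[C@H]1C(C)=CC[C@]1(O)C(C)C | intermediate
17 | (1S,2R)-2-[(1R,3Z,5E)-1-{[tert-butyl(dimethyl)silyl]oxy}-5-(hydroxyimino)-3-methylpent-3-en-1-yl]-3-methyl-1-(propan-2-yl)cyclopent-3-en-1-ol | CC(C)(C)[Si](C)(C)O[C@H](C/C(C)=C\C=N\O)[C@H]1C(C)=CC[C@]1(O)C(C)C | intermediate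
18 | hydroximoyl chloride of 17 (C10 bears Cl, Z at C=N) | CC(C)(C)[Si](C)(C)O[C@H](C/C(C)=C\C(Cl)=N\O)[C@H]1C(C)=CC[C@]1(O)C(C)C | intermediate
19 | nitrile oxide of 17 (C10≡N–O) | CC(C)(C)[Si](C)(C)O[C@H](C/C(C)=C\C#[N+][O-])[C@H]1C(C)=CC[C@]1(O)C(C)C | intermediate
20 | 6α-[tert-butyl(dimethyl)silyloxy]-2β,10-(epoxynitrilo)dauc-8-en-4β-ol (tricyclic isoxazoline, O on C2, C=N at C10) | CC(C)(C)[Si](C)(C)O[C@@H]1CC(C)=CC2=NO[C@H]3C[C@](O)(C(C)C)[C@@H]1[C@@]23C | intermediate
21 | 6α-[tert-butyl(dimethyl)silyloxy]-10-iminodauc-8-ene-2β,4β-diol | CC(C)(C)[Si](C)(C)O[C@@H]1CC(C)=CC(=N)[C@@]2(C)[C@@H](O)C[C@](O)(C(C)C)[C@@H]12 | intermediate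
22 | 6α-[tert-butyl(dimethyl)silyloxy]-2β,4β-dihydroxydauc-8-en-10-one | CC(C)(C)[Si](C)(C)O[C@@H]1CC(C)=CC(=O)[C@@]2(C)[C@@H](O)C[C@](O)(C(C)C)[C@@H]12 | intermediate
23 | 6α-[tert-butyl(dimethyl)silyloxy]-4β,10α-dihydroxydauc-8-en-2β-yl pent-4-enoate | CC(C)(C)[Si](C)(C)O[C@@H]1CC(C)=C[C@H](O)[C@@]2(C)[C@@H](OC(=O)CCC=C)C[C@](O)(C(C)C)[C@@H]12 | intermediate
24 | 6α-[tert-butyl(dimethyl)silyloxy]-8α,9α-epoxy-4β,10α-dihydroxydaucan-2β-yl pent-4-enoate | CC(C)(C)[Si](C)(C)O[C@@H]1C[C@]2(C)O[C@@H]2[C@H](O)[C@@]2(C)[C@@H](OC(=O)CCC=C)C[C@](O)(C(C)C)[C@@H]12 | intermediate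
25 | 8α,9α-epoxy-4β,6α,10α-trihydroxydaucan-2β-yl pent-4-enoate | O[C@@H]1C[C@]2(C)O[C@@H]2[C@H](O)[C@@]2(C)[C@@H](OC(=O)CCC=C)C[C@](O)(C(C)C)[C@@H]12 | intermediate
26 | angelic acid, (2Z)-2-methylbut-2-enoic acid | C/C=C(/C)C(=O)O | starting material
27 | 6α,10α-bis[(2Z)-2-methylbut-2-enoyloxy]-8α,9α-epoxy-4β-hydroxydaucan-2β-yl pent-4-enoate | C/C=C(/C)C(=O)O[C@@H]1C[C@]2(C)O[C@@H]2[C@H](OC(=O)/C(C)=C\C)[C@@]2(C)[C@@H](OC(=O)CCC=C)C[C@](O)(C(C)C)[C@@H]12 | intermediate
28 | 6α,10α-bis[(2Z)-2-methylbut-2-enoyloxy]-8α,9α-epoxydaucane-2β,4β-diol, (1R,2S,4S,5R,6R,8S,9R,10R) | C/C=C(/C)C(=O)O[C@@H]1C[C@]2(C)O[C@@H]2[C@H](OC(=O)/C(C)=C\C)[C@@]2(C)[C@@H](O)C[C@](O)(C(C)C)[C@@H]12 | target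

**Totals**

Total step count: 20. Longest linear sequence: 20 steps (1 → 28).

**Steps most likely to fail**

Step 14 (key cycloaddition). The seven-membered fused closure creates a quaternary centre and is slow, so dimerisation of the nitrile oxide to the furoxan, or closure through the distal alkene carbon C2 (bridged eight-membered mode), may outrun it. The fallback sets out from 17 and avoids a free nitrile oxide: heating 17 in toluene (sealed tube, about 150 °C) should cause the thermal intramolecular oxime–olefin cycloaddition (1,2-prototropy to the N–H nitrone, then [3+2] across C1=C2 under the same tether control) to give the N–H isoxazolidine F1 (6α-silyloxy-2β,10-(epoxyimino)dauc-8-en-4β-ol). N-Chlorination with N-chlorosuccinimide and dehydrochlorination with Et3N should then convert F1 into isoxazoline 20, where the route is rejoined.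

Step 19 (double angeloylation). The angeloyl group may isomerise to the tigloyl group during activation, and acylation of the neopentylic, epoxide-flanked 10α-OH may be slow. The fallback sets out from 25 and builds the Z esters on the molecule instead of transferring them: esterification of both secondary hydroxyls with 2-[bis(2,2,2-trifluoroethoxy)phosphoryl]propanoic acid (N,N'-dicyclohexylcarbodiimide, DMAP, CH2Cl2) should give the bis(phosphonopropanoate) F2. A double Still–Gennari olefination of F2 with acetaldehyde (KN(SiMe3)2, 18-crown-6, THF, −78 °C) should then give the two (Z)-2-methylbut-2-enoates and so return to 27.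

Step 8 (allylation of aldehyde 10). The ring double bond may migrate into conjugation with the aldehyde (which erases the C5 stereocentre), and chelation may be incomplete, eroding facial control at C6. The fallback sets out from crude 10 and returns at 11: reagent-controlled allylboration at −78 °C in Et2O under anhydrous, neutral conditions with the enantiomer of B-(2-methylprop-2-en-1-yl)diisopinocampheylborane that delivers the (R) carbinol, followed by ethanolamine work-up, should give 11 directly. This replaces substrate chelation by reagent control and makes no new compound (F0).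

**Further compounds**

F1 | step 14 | 6α-[tert-butyl(dimethyl)silyloxy]-2β,10-(epoxyimino)dauc-8-en-4β-ol (N–H isoxazolidine, C10 configuration undefined) | CC(C)(C)[Si](C)(C)O[C@@H]1CC(C)=CC2NO[C@H]3C[C@](O)(C(C)C)[C@@H]1[C@@]23C
F2 | step 19 | 6α,10α-bis{2-[bis(2,2,2-trifluoroethoxy)phosphoryl]propanoyloxy}-8α,9α-epoxy-4β-hydroxydaucan-2β-yl pent-4-enoate (phosphonate α-carbons undefined) | CC(C(=O)O[C@@H]1C[C@]2(C)O[C@@H]2[C@H](OC(=O)C(C)P(=O)(OCC(F)(F)F)OCC(F)(F)F)[C@@]2(C)[C@@H](OC(=O)CCC=C)C[C@](O)(C(C)C)[C@@H]12)P(=O)(OCC(F)(F)F)OCC(F)(F)F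
F0 | step 8 | none | none
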